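0.410 mM of working catalyst, the charge of free catalyst less the charge of impurity, set against 0.30 M of starting material, is the number over which two chemists disagree before any of these set-ups has run.

in all of them: free catalyst 0.60 mM; impurity 0.19 mM

| charge | starting material | reagent | remark | time |
|---|---|---|---|---|
| Wednesday's | 0.30 M | 0.315 M | a single well-mixed tank run continuously and read at steady state, 2.5 h in it on average |  |
| Monday's | 0.30 M | 0.315 M | a closed flask charged with all of it at once and left for 2.5 h | 2.5 h |
| Friday's | 0.30 M | 0.315 M (fed, over 2.00 h) | all but reagent at the start; reagent goes in evenly over 2.00 h, the run ends at 2.5 h | 2.5 h |
| Thursday's | 0.30 M (fed, over 2.00 h) | 0.315 M | a stirred flask in which starting material is dosed at a steady rate over 2.00 h without added volume, worked up at 2.5 h | 2.5 h |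

    reagent + free catalyst → catalyst intermediate A (k1 = 49.3 M⁻¹ min⁻¹)
    starting material + catalyst intermediate A → catalyst intermediate B (k2 = 121 M⁻¹ min⁻¹)
    catalyst intermediate B → free catalyst + product (k3 = 3.50 min⁻¹)
    free catalyst + impurity → spent catalyst A (k4 = 28500 M⁻¹ min⁻¹)
    2 free catalyst → spent catalyst B (k5 = 41.2 M⁻¹ min⁻¹)

- the set-up with the highest amount of product at the outlet or at the end, in percent of the starting material put in ("none" if the first two lie within 2 percentage points) (Wednesday's / Monday's / Friday's / Thursday's / none)
- amount of product at the outlet or at the end, in percent of the starting material put in, Wednesday's
- amount of product at the outlet or at the end, in percent of the starting material put in, Monday's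
- amount of product at the outlet or at the end, in percent of the starting material put in, Friday's
- amount of product at the outlet or at the end, in percent of the starting material put in, Thursday's

- where a step has two of a species, its rate is k times that concentration squared, and two are used at each turn
- the stated concentrations are those of everything mixed, before any reaction; amounts are the same in each set-up
- the feed brings no volume worth counting
- run time (Monday's): 2.5 h

The first chemist asks for the end state: the 0.30 M of starting material is less than the 0.315 M of reagent, which makes it the limiting reagent, so the end state is that starting material turned into product. With free catalyst held at its charge, as if it never ran down, reagent has a half-life of 0.39 h by the first step, so the 2.5 h of Monday's flask holds 6.41 half-lives and leaves 1.18% of the reagent, which to this chemist means a finished flask.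

The second chemist, whose reckoning I commit to, grants that end and asks how fast it is approached. With free catalyst held at its charge, impurity has a half-life of 0.0405 min by the fourth step, far shorter than the run, so its 0.19 mM of catalyst is counted as lost at the outset and the 0.410 mM that remains goes round. One round at charged concentrations lasts 0.378 min, and the third step, the rate-limiting step, takes 75.7% of it, longer than the first two together. The catalyst clock, the time the whole charge of starting material needs to pass through the working catalyst at that opening round, is then 276 min, so Monday's flask should show about 54.3% after 2.5 h, a figure that takes no account of falling concentrations.

The forecast stands on the second side but lower than this reckoning, with 46% for Monday's (range 42% to 50%), 39% for Thursday's, 38.7% for Wednesday's and 25% for Friday's, and it names Monday's as best, on the ground that “every set-up is catalyst-limited and none gets near completion”.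

Monday's flask gives 45.9%, higher than Thursday's 41.0%, Wednesday's 38.6% and Friday's 25.0%, so the best is Monday's, while the first chemist's end state does appear in Monday's flask at 25.0 h, where product stands at >99.9%. Monday's 45.9% is 0.846 of the figure from the clock. With impurity at 7.6 × 10⁻⁵ M and the other charges as in Monday's, the clock comes to 216 min, shorter than Monday's 276 min, which through that same factor points to 58.7%, and that flask gives 55.5%.

The rate constants are invented; the rest is arithmetic.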